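## Analysis of the target

Euchrenone b2 (24) is an isoflavone: a 4H-chromen-4-one (ring A fused to pyranone ring C) that carries ring B on C3. Ring A is hexasubstituted, with hydroxyls on C5 and C7, prenyl groups on C6 and C8, and the fusion carbons C4a and C8a. Ring B is a 2-prenylresorcinol joined through C1', with hydroxyls on C2' and C4' and the prenyl group on C3'. There is no stereocentre, and each side-chain alkene ends in two methyl groups, so no configuration has to be set in the target. The sensitive parts are the three trisubstituted alkenes, each next to at least one phenol: strong acid closes such pairs to dimethylchromans, electrophilic halogen and hydrogenation attack the alkenes, and the free polyphenol is easily oxidised. The difficulty is regiochemical and steric: three prenyl groups must sit on carbon, each between two oxygens, and the C4 carbonyl must be joined to C4a, which is flanked on both sides. The plan rests on two features. C4 is a single carbonyl carbon between C4a and C3, so it can enter as carbon monoxide. Before ring C is closed, ring A is a threefold-symmetric phloroglucinol whose three oxygens, and the three carbons between them, are equivalent.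

## Retrosynthetic reasoning

**24 to 22 (through 23).** The first cut is the O1–C2 bond of ring C, together with the five phenol protecting groups. This opens the pyranone to the open-chain β-methoxy enone 23, whose fully acetal-protected form is 22. In the forward direction acid has to free the phenols, after which a hydroxyl ortho to the ketone adds to C2 and the methoxy group leaves. The two oxygens ortho to the ketone in 23 are equivalent, so either may become O1. The cut is placed here because it leaves only one step after the key step, and because the enone geometry of 22 does not matter once C2 passes through an sp3 stage.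

**22 to 9, 21 and 20.** The C4a–C4 and C4–C3 bonds are cut together, which releases C4 as carbon monoxide 21 and leaves the ring A iodide 9 and the ring B alkenylboronate 20. Cutting here separates the molecule into two aromatic halves of similar size, each already carrying its prenyl groups. The forward reaction has to make the hindered aryl–carbonyl bond by migration of the aryl group onto coordinated 21 at palladium, not by acylation of a deactivated or wrongly directed arene. It is neutral to basic, so the alkenes, the acetals and the enol ether are not at risk.

**9 to 7, 5, 2 and 1.** The three ring substituents of 9 are removed one at a time, iodine first and then the two prenyl groups (from 3), down to the tris-acetal 2 of phloroglucinol 1. Every ring hydrogen in 2, 5 and 7 lies between two acetal oxygens, so each directed metalation (aryllithiums 4, 6 and 8) has only equivalent sites to choose from. This is the reason for keeping ring A open and symmetric until after the key step.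

**20 to 19, 17, 13 and 14.** The boronate is traced to the enol triflate 19, and that to the α-methoxy ketone 17, which is cut at the aryl–carbonyl bond into aryllithium 15 and the Weinreb amide 14. A route through electrophilic halogenation of an enol ether double bond and elimination was not used, because the prenyl alkene of ring B would compete for the electrophile. Sulfonylation of the enolate 18 needs no such reagent, and the enolate fixes one double-bond geometry.

**13 to 11, 10 and 3.** The prenyl group of 13 is removed from C2 of the bis-acetal 11 of resorcinol 10. The position between the two acetals is metalated first (aryllithium 12), which places the prenyl group at C3' of the target. The later metalation to 15 can then only go next to one acetal, at the carbon that becomes C1'.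

## Alternatives that were turned down

**Alternative 1: ring C closed at carbon by intramolecular acylation.**
- Disconnection: the C4–C4a bond. The aryloxyacrylic acid A2, activated as a mixed anhydride, would acylate an ortho carbon of its own 3,5-bis(allyloxy)phenoxy ring to give the chromone A1.
- For it: the acylation is intramolecular and lands on a doubly activated, symmetric ring, so there is no regiochemical choice. It needs no gas under pressure and no transition metal, and it delivers the chromone directly. On reliability of the ring-forming event it is stronger than an intermolecular three-component coupling between crowded partners.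
- Against it: A1 has none of the three carbon-bound side chains. All of them would still have to be moved from oxygen to carbon (the rearrangement of Alternative 3) and each allyl group converted to prenyl. The benzyl ether would then have to be removed without hydrogenolysis, which the alkenes exclude. That is several steps after the key step, each carrying its own selectivity question.
- Comparison: the chosen route gives up the easy ring closure, but all three prenyl groups are in place before the key step and only one step follows it.

**Alternative 2: ring B built by benzannulation.**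
- Disconnection: four bonds of ring B (C5'–C6', C2'–C3', C4'–C5', C1'–C2'). Irradiation of the diazo ketone A4 would give a vinylketene by Wolff rearrangement. Cycloaddition with the siloxyalkyne A5, ring opening of the cyclobutenone and six-electron electrocyclisation would give A3.
- For it: the polarity of A5 fixes the C3' prenyl group between the two ring B oxygens, and the C2' hydroxyl and the C4' silyl ether emerge differentiated. It forms four bonds in one operation, where the chosen key step forms two.
- Against it: ring B of 24 is a 2-prenylresorcinol, which the chosen route reaches in two steps from 10, so building it atom by atom is poor economy. A4 already contains the complete diprenylated chromone with a functionalised C3, so ring A and ring C would have to be solved first by other means. The chromone absorbs light itself and can add to the prenyl alkenes. A4 and A5 each take several steps to make.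
- Comparison: the chosen route is shorter and puts its risk in a thermal catalytic step that tolerates the alkenes.

**Alternative 3: triple Claisen rearrangement.**
- Disconnection: the three aryl–CH2 bonds at C6, C8 and C3'. Heating the tris(allyl ether) A1, or Lewis acid catalysis by a lanthanide complex, would move the allyl groups from O5, O7 and O2' to carbon and give A6.
- For it: three carbon–carbon bonds in one operation, no organometallic reagent, and trivially selective O-allylation beforehand. On bonds formed per step it beats the chosen key step.
- Against it:
  - It delivers allyl groups, not prenyl groups, because a prenyl ether would rearrange with allylic inversion. Three cross-metatheses with a second-generation Grubbs catalyst would be needed afterwards.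
  - The O7 allyl group has two ortho carbons (C6 and C8) and the O5 group only one (C6), so the outcome depends on the order of migration.
  - The O5 ether beside the carbonyl is slow to rearrange, and ortho-allylphenols cyclise to dihydrobenzofurans at the temperatures required.
  - The benzyl ether must still be removed in the presence of three alkenes.
- Comparison: the chosen route installs prenyl groups directly by metalation, with the regiochemistry fixed by symmetry instead of by relative migration rates.

Key step: step 10

Remark on the chemistry: the configuration of the methoxyvinyl double bond has no bearing on 24, because C2 becomes sp3 during ring closure. The route carries the isomer that enolate geometry fixes (OMe cis to boron in 20, cis to the carbonyl in 22); the other isomer would serve equally.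

## Route

**Step 1**
Reactants: 1 phloroglucinol
Product: 2 1,3,5-tris(methoxymethoxy)benzene
Conditions: MOMCl (3.6 equiv), iPr2NEt (4.5 equiv), DMF, 0 °C → rt
Reagents that add atoms: chloromethyl methyl ether, COCCl
Why: Base-mediated O-alkylation of the three phenols with an α-chloro ether (Williamson-type acetal formation); the weakly basic amine keeps the phenoxide concentration low, which disfavours C-alkylation of the phloroglucinol nucleus.

**Step 2**
Reactants: 2 1,3,5-tris(methoxymethoxy)benzene; 3 prenyl bromide (1-bromo-3-methylbut-2-ene)
Product: 5 1,3,5-tris(methoxymethoxy)-2-(3-methylbut-2-enyl)benzene, via aryllithium 4 (not isolated)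
Conditions: n-BuLi (1.05 equiv), THF, 0 °C; CuI (10 mol %), then 3, −78 °C → rt
Reagents that add atoms: none
Why: Directed ortho-metalation removes a ring proton held between two chelating acetal groups, and by threefold symmetry all three sites are the same; the aryllithium, relayed through a catalytic arylcopper, should displace bromide at the primary carbon of 3, since attack at the other allylic terminus would build a quaternary centre.

**Step 3**
Reactants: 5 1,3,5-tris(methoxymethoxy)-2-(3-methylbut-2-enyl)benzene; 3 prenyl bromide
Product: 7 1,3,5-tris(methoxymethoxy)-2,4-bis(3-methylbut-2-enyl)benzene, via aryllithium 6 (not isolated)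
Conditions: n-BuLi (1.1 equiv), THF, 0 °C; CuI (10 mol %), then 3, −78 °C → rt
Reagents that add atoms: none
Why: Second directed ortho-metalation at one of the two equivalent ring positions, each still flanked by two acetals, followed by the same copper-catalysed allylic substitution; ring deprotonation should outrun removal of a side-chain CH2 proton because the ring proton lies between the two chelating groups.

**Step 4**
Reactants: 7 1,3,5-tris(methoxymethoxy)-2,4-bis(3-methylbut-2-enyl)benzene
Product: 9 2-iodo-1,3,5-tris(methoxymethoxy)-4,6-bis(3-methylbut-2-enyl)benzene, via aryllithium 8 (not isolated)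
Conditions: n-BuLi (1.2 equiv), THF, 0 °C; I2 (1.05 equiv), THF, −78 °C → rt; aq Na2S2O3
Reagents that add atoms: iodine, II
Why: Third directed ortho-metalation at the only ring proton left, then electrophilic iodination of the aryllithium, which at −78 °C should be far faster than any reaction of I2 with the trisubstituted alkenes.

**Step 5**
Reactants: 10 resorcinol
Product: 11 1,3-bis(methoxymethoxy)benzene
Conditions: MOMCl (2.4 equiv), iPr2NEt (3 equiv), CH2Cl2, 0 °C → rt
Reagents that add atoms: chloromethyl methyl ether, COCCl
Why: O-Alkylation of both phenols as in step 1 (Williamson-type acetal formation).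

**Step 6**
Reactants: 11 1,3-bis(methoxymethoxy)benzene; 3 prenyl bromide
Product: 13 1,3-bis(methoxymethoxy)-2-(3-methylbut-2-enyl)benzene, via aryllithium 12 (not isolated)
Conditions: n-BuLi (1.1 equiv), THF, 0 °C → rt; CuI (10 mol %), then 3, −78 °C → rt
Reagents that add atoms: none
Why: Directed ortho-metalation goes to C2, the one position activated by both acetals, and copper-catalysed allylic substitution then places the prenyl group between the two oxygens.

**Step 7**
Reactants: 13 1,3-bis(methoxymethoxy)-2-(3-methylbut-2-enyl)benzene; 14 N,2-dimethoxy-N-methylacetamide
Product: 17 1-[2,4-bis(methoxymethoxy)-3-(3-methylbut-2-enyl)phenyl]-2-methoxyethan-1-one, via aryllithium 15 (not isolated), via lithium hemiaminal adduct 16 (not isolated)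
Conditions: s-BuLi (1.2 equiv), TMEDA (1.2 equiv), THF, −78 °C; 14, −78 → 0 °C; then H2O
Reagents that add atoms: none
Why: With C2 blocked, directed ortho-metalation can only go to C4 (equivalent to C6), the remaining site next to an acetal; in the Weinreb ketone synthesis the aryllithium adds once to 14 and the chelated adduct 16 cannot collapse to the ketone until the aqueous quench, so no tertiary alcohol should form.

**Step 8**
Reactants: 17 1-[2,4-bis(methoxymethoxy)-3-(3-methylbut-2-enyl)phenyl]-2-methoxyethan-1-one
Product: 19 (Z)-1-[2,4-bis(methoxymethoxy)-3-(3-methylbut-2-enyl)phenyl]-2-methoxyvinyl trifluoromethanesulfonate, via potassium enolate 18 (not isolated)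
Conditions: KN(SiMe3)2 (1.1 equiv), THF, −78 °C; PhNTf2 (1.15 equiv), −78 → 0 °C
Reagents that add atoms: N-phenylbis(trifluoromethanesulfonimide), O=S(=O)(N(c1ccccc1)S(=O)(=O)C(F)(F)F)C(F)(F)F
Why: Ketone 17 has a single enolisable position, and the enolate should form with O− and OMe cis (Z), since the other geometry presses OMe against the ortho-substituted aryl group (allylic 1,3-strain) and gives up the potassium chelate; O-sulfonylation (enol triflate formation) fixes this geometry without any electrophile that could attack the prenyl alkene.

**Step 9**
Reactants: 19 (Z)-1-[2,4-bis(methoxymethoxy)-3-(3-methylbut-2-enyl)phenyl]-2-methoxyvinyl trifluoromethanesulfonate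
Product: 20 (E)-2-{1-[2,4-bis(methoxymethoxy)-3-(3-methylbut-2-enyl)phenyl]-2-methoxyvinyl}-4,4,5,5-tetramethyl-1,3,2-dioxaborolane
Conditions: B2pin2 (1.2 equiv), PdCl2(PPh3)2 (3 mol %), PPh3 (6 mol %), KOPh (1.5 equiv), toluene, 50 °C
Reagents that add atoms: bis(pinacolato)diboron, CC1(C)OB(OC1(C)C)B1OC(C)(C)C(C)(C)O1
Why: Miyaura borylation of an alkenyl triflate: oxidative addition to zerovalent palladium, exchange with phenoxide, transmetalation with B2pin2 and reductive elimination all go with retention at the alkenyl carbon, so boron takes the place of the triflate oxygen cis to OMe; KOPh is too weak a base to drive Suzuki coupling of 20 with unreacted 19.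

**Step 10**
Reactants: 9 2-iodo-1,3,5-tris(methoxymethoxy)-4,6-bis(3-methylbut-2-enyl)benzene; 21 carbon monoxide; 20 (E)-2-{1-[2,4-bis(methoxymethoxy)-3-(3-methylbut-2-enyl)phenyl]-2-methoxyvinyl}-4,4,5,5-tetramethyl-1,3,2-dioxaborolane (1.5 equiv)
Product: 22 (Z)-2-[2,4-bis(methoxymethoxy)-3-(3-methylbut-2-enyl)phenyl]-3-methoxy-1-[2,4,6-tris(methoxymethoxy)-3,5-bis(3-methylbut-2-enyl)phenyl]prop-2-en-1-one
Conditions: Pd(OAc)2 (5 mol %), P(1-Ad)2(n-Bu) (10 mol %), K2CO3 (3 equiv), CO (5 bar), toluene–H2O (20:1), 80 °C
Reagents that add atoms: none
Why: This is a carbonylative Suzuki–Miyaura coupling, the known three-component synthesis of aryl vinyl ketones from aryl iodides, CO and alkenylboron reagents. Pd(OAc)2 is reduced in the flask to a zerovalent palladium–phosphine complex; oxidative addition into the C–I bond of 9 gives an arylpalladium iodide, CO coordinates and the aryl group migrates onto it to give the aroylpalladium complex (C4a–C4), base-assisted transmetalation with 20 delivers the alkenyl group, and reductive elimination forms C4–C3 and returns zerovalent palladium. No ring is closed and no stereocentre is created; the alkenyl carbon is transferred with retention, so the methoxy group should end cis to the new carbonyl (Z). The selectivity needed is carbonylative over direct coupling: the two ortho acetal groups hold back transmetalation at the crowded arylpalladium stage while migration onto CO relieves that crowding, and 5 bar of CO keeps the metal saturated, so insertion should come first. The electron-rich, bulky phosphine is there to speed oxidative addition of the electron-rich, hindered iodide and to promote reductive elimination from the congested acyl(alkenyl)palladium complex. The aroylpalladium complex must also be captured by the boronate and not by water or hydroxide, which is addressed by keeping water to a few equivalents and using 20 in excess. Carbonate base at 80 °C should leave the three prenyl groups, the five acetals and the enol ether untouched.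

**Step 11**
Reactants: 22 (Z)-2-[2,4-bis(methoxymethoxy)-3-(3-methylbut-2-enyl)phenyl]-3-methoxy-1-[2,4,6-tris(methoxymethoxy)-3,5-bis(3-methylbut-2-enyl)phenyl]prop-2-en-1-one
Product: 24 euchrenone b2, via pentahydroxy methoxyenone 23 (not isolated)
Conditions: conc. aq HCl diluted to ca. 1 M in MeOH, 40 °C
Reagents that add atoms: none
Why: Acid-catalysed acetal exchange with the solvent frees the five phenols; either of the two equivalent hydroxyls ortho to the ketone then adds to C2 of the β-methoxy enone (6-endo-trig oxa-Michael addition) and methanol is eliminated, an addition–elimination driven by the aromatic 4-pyranone and the hydrogen bond from the C5 hydroxyl to the C4 carbonyl; the enone geometry is erased at the sp3 stage.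

## Compound list

1 | phloroglucinol (benzene-1,3,5-triol) | Oc1cc(O)cc(O)c1 | starting material
2 | 1,3,5-tris(methoxymethoxy)benzene | COCOc1cc(OCOC)cc(OCOC)c1 | intermediate
3 | prenyl bromide (1-bromo-3-methylbut-2-ene) | CC(C)=CCBr | starting material
4 | [2,4,6-tris(methoxymethoxy)phenyl]lithium | [Li]c1c(OCOC)cc(OCOC)cc1OCOC | intermediate
5 | 1,3,5-tris(methoxymethoxy)-2-(3-methylbut-2-enyl)benzene | COCOc1cc(OCOC)c(CC=C(C)C)c(OCOC)c1 | intermediate
6 | [2,4,6-tris(methoxymethoxy)-3-(3-methylbut-2-enyl)phenyl]lithium | [Li]c1c(OCOC)cc(OCOC)c(CC=C(C)C)c1OCOC | intermediate
7 | 1,3,5-tris(methoxymethoxy)-2,4-bis(3-methylbut-2-enyl)benzene | COCOc1cc(OCOC)c(CC=C(C)C)c(OCOC)c1CC=C(C)C | intermediate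
8 | [2,4,6-tris(methoxymethoxy)-3,5-bis(3-methylbut-2-enyl)phenyl]lithium | [Li]c1c(OCOC)c(CC=C(C)C)c(OCOC)c(CC=C(C)C)c1OCOC | intermediate
9 | 2-iodo-1,3,5-tris(methoxymethoxy)-4,6-bis(3-methylbut-2-enyl)benzene | COCOc1c(I)c(OCOC)c(CC=C(C)C)c(OCOC)c1CC=C(C)C | intermediate
10 | resorcinol (benzene-1,3-diol) | Oc1cccc(O)c1 | starting material
11 | 1,3-bis(methoxymethoxy)benzene | COCOc1cccc(OCOC)c1 | intermediate
12 | [2,6-bis(methoxymethoxy)phenyl]lithium | [Li]c1c(OCOC)cccc1OCOC | intermediate
13 | 1,3-bis(methoxymethoxy)-2-(3-methylbut-2-enyl)benzene | COCOc1cccc(OCOC)c1CC=C(C)C | intermediate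
14 | N,2-dimethoxy-N-methylacetamide | COCC(=O)N(C)OC | starting material
15 | [2,4-bis(methoxymethoxy)-3-(3-methylbut-2-enyl)phenyl]lithium | [Li]c1ccc(OCOC)c(CC=C(C)C)c1OCOC | intermediate
16 | lithium 1-[2,4-bis(methoxymethoxy)-3-(3-methylbut-2-enyl)phenyl]-2-methoxy-1-[methoxy(methyl)amino]ethan-1-olate (racemic) | [Li+].COCC([O-])(N(C)OC)c1ccc(OCOC)c(CC=C(C)C)c1OCOC | intermediate
17 | 1-[2,4-bis(methoxymethoxy)-3-(3-methylbut-2-enyl)phenyl]-2-methoxyethan-1-one | COCC(=O)c1ccc(OCOC)c(CC=C(C)C)c1OCOC | intermediate
18 | potassium (Z)-1-[2,4-bis(methoxymethoxy)-3-(3-methylbut-2-enyl)phenyl]-2-methoxyethen-1-olate | [K+].CO/C=C(\[O-])c1ccc(OCOC)c(CC=C(C)C)c1OCOC | intermediate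
19 | (Z)-1-[2,4-bis(methoxymethoxy)-3-(3-methylbut-2-enyl)phenyl]-2-methoxyvinyl trifluoromethanesulfonate | CO/C=C(\OS(=O)(=O)C(F)(F)F)c1ccc(OCOC)c(CC=C(C)C)c1OCOC | intermediate
20 | (E)-2-{1-[2,4-bis(methoxymethoxy)-3-(3-methylbut-2-enyl)phenyl]-2-methoxyvinyl}-4,4,5,5-tetramethyl-1,3,2-dioxaborolane | CO/C=C(\B1OC(C)(C)C(C)(C)O1)c1ccc(OCOC)c(CC=C(C)C)c1OCOC | intermediate
21 | carbon monoxide | [C-]#[O+] | starting material
22 | (Z)-2-[2,4-bis(methoxymethoxy)-3-(3-methylbut-2-enyl)phenyl]-3-methoxy-1-[2,4,6-tris(methoxymethoxy)-3,5-bis(3-methylbut-2-enyl)phenyl]prop-2-en-1-one | CO/C=C(\C(=O)c1c(OCOC)c(CC=C(C)C)c(OCOC)c(CC=C(C)C)c1OCOC)c1ccc(OCOC)c(CC=C(C)C)c1OCOC | intermediate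
23 | (Z)-2-[2,4-dihydroxy-3-(3-methylbut-2-enyl)phenyl]-3-methoxy-1-[2,4,6-trihydroxy-3,5-bis(3-methylbut-2-enyl)phenyl]prop-2-en-1-one | CO/C=C(\C(=O)c1c(O)c(CC=C(C)C)c(O)c(CC=C(C)C)c1O)c1ccc(O)c(CC=C(C)C)c1O | intermediate
24 | euchrenone b2, 3-[2,4-dihydroxy-3-(3-methylbut-2-enyl)phenyl]-5,7-dihydroxy-6,8-bis(3-methylbut-2-enyl)-4H-chromen-4-one | CC(C)=CCc1c(O)ccc(-c2coc3c(CC=C(C)C)c(O)c(CC=C(C)C)c(O)c3c2=O)c1O | target

## Step count and the least certain steps

Total: 11 steps. Longest linear sequence: 7 steps (steps 5 to 11, from resorcinol 10). The ring A branch (steps 1 to 4) joins at step 10.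

**Step 10 (key step).** Three things can go wrong.
- Direct coupling without uptake of CO, if transmetalation overtakes migration onto CO.
- Hydrolytic capture of the aroylpalladium complex by water or hydroxide before the hindered boronate arrives.
- Protodeboronation of the electron-rich alkenylboronate at 80 °C.

All three stem from slow transmetalation between two crowded partners. Fallback: C4 would be brought in as a formyl group and the two halves joined by carbonyl addition.
- Starting from 7, aryllithium 8 (formed as in step 4) would be quenched with DMF to give 2,4,6-tris(methoxymethoxy)-3,5-bis(3-methylbut-2-enyl)benzaldehyde F1.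
- Nozaki–Hiyama–Kishi coupling of F1 with triflate 19 (CrCl2, NiCl2 cat., DMF, rt) should give the racemic allylic alcohol (Z)-2-[2,4-bis(methoxymethoxy)-3-(3-methylbut-2-enyl)phenyl]-3-methoxy-1-[2,4,6-tris(methoxymethoxy)-3,5-bis(3-methylbut-2-enyl)phenyl]prop-2-en-1-ol F2.
- Oxidation of this benzylic, allylic alcohol with MnO2 in CH2Cl2 would return to the route at 22.

**Step 11.** Protonation of a prenyl alkene by the mineral acid, followed by capture by a neighbouring phenol (chroman formation) or by chloride, can compete with acetal cleavage, since each of the three alkenes sits next to at least one hydroxyl once the acetals are gone. Fallback: starting from 22, the acetals would be cleaved without protic acid by ZnBr2 and propane-1-thiol in CH2Cl2 at 0 °C, where the thiol takes up the methoxymethyl group. This gives 23, now isolated, and K2CO3 in MeOH at rt would close ring C by phenoxide addition–elimination, returning to the route at 24. No compound outside the numbered ones is made (F0).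

**Step 4 (and step 3 before it).** On the increasingly crowded ring, deprotonation of a side-chain CH2 group, which is both benzylic and allylic, may compete with removal of the last ring proton, and the aryllithium may be incompletely formed. Fallback: the aryllithiums would be made by halogen–lithium exchange instead of deprotonation.
- Starting from 2, NBS (3 equiv) in MeCN at 0 °C should give 1,3,5-tribromo-2,4,6-tris(methoxymethoxy)benzene F3.
- Bromine–lithium exchange (n-BuLi, THF, −78 °C) and copper-catalysed reaction with 3 would give 1,3-dibromo-2,4,6-tris(methoxymethoxy)-5-(3-methylbut-2-enyl)benzene F4.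
- A second exchange and prenylation would give 2-bromo-1,3,5-tris(methoxymethoxy)-4,6-bis(3-methylbut-2-enyl)benzene F5.
- A third exchange at −78 °C, where side-chain deprotonation cannot compete, gives aryllithium 8, and I2 then returns to the route at 9.

**Step 7.** Here the ring position is activated by only one acetal, so lateral deprotonation of the prenyl CH2 group (which lies between two acetals) is a more serious competitor than in ring A; enolisation of amide 14 by the aryllithium is a lesser concern. Fallback: the aryllithium would be generated by exchange from a bromide.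
- Starting from 4-bromobenzene-1,3-diol F6 (purchased), MOMCl and iPr2NEt would give 1-bromo-2,4-bis(methoxymethoxy)benzene F7.
- LiN(iPr)2 in THF at −78 °C deprotonates between the two acetals without touching the bromide, and CuI with 3 would give 1-bromo-2,4-bis(methoxymethoxy)-3-(3-methylbut-2-enyl)benzene F8.
- n-BuLi at −78 °C then gives aryllithium 15 by bromine–lithium exchange, which rejoins the route at 15 and goes on with 14 to 17.

## Further compounds

F1 | step 10 | 2,4,6-tris(methoxymethoxy)-3,5-bis(3-methylbut-2-enyl)benzaldehyde | O=Cc1c(OCOC)c(CC=C(C)C)c(OCOC)c(CC=C(C)C)c1OCOC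
F2 | step 10 | (Z)-2-[2,4-bis(methoxymethoxy)-3-(3-methylbut-2-enyl)phenyl]-3-methoxy-1-[2,4,6-tris(methoxymethoxy)-3,5-bis(3-methylbut-2-enyl)phenyl]prop-2-en-1-ol (racemic) | CO/C=C(\C(O)c1c(OCOC)c(CC=C(C)C)c(OCOC)c(CC=C(C)C)c1OCOC)c1ccc(OCOC)c(CC=C(C)C)c1OCOC
F0 | step 11 | none | none
F3 | step 4 | 1,3,5-tribromo-2,4,6-tris(methoxymethoxy)benzene | COCOc1c(Br)c(OCOC)c(Br)c(OCOC)c1Br
F4 | step 4 | 1,3-dibromo-2,4,6-tris(methoxymethoxy)-5-(3-methylbut-2-enyl)benzene | COCOc1c(Br)c(OCOC)c(CC=C(C)C)c(OCOC)c1Br
F5 | step 4 | 2-bromo-1,3,5-tris(methoxymethoxy)-4,6-bis(3-methylbut-2-enyl)benzene | COCOc1c(Br)c(OCOC)c(CC=C(C)C)c(OCOC)c1CC=C(C)C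
F6 | step 7 | 4-bromobenzene-1,3-diol | Oc1ccc(Br)c(O)c1
F7 | step 7 | 1-bromo-2,4-bis(methoxymethoxy)benzene | COCOc1ccc(Br)c(OCOC)c1
F8 | step 7 | 1-bromo-2,4-bis(methoxymethoxy)-3-(3-methylbut-2-enyl)benzene | COCOc1ccc(Br)c(OCOC)c1CC=C(C)C
A1 | alternative 1 | 5,7-bis(allyloxy)-3-[2-(allyloxy)-4-(benzyloxy)phenyl]-4H-chromen-4-one | C=CCOc1cc(OCC=C)c2c(c1)occ(-c1ccc(OCc3ccccc3)cc1OCC=C)c2=O
A2 | alternative 1 | (Z)-3-[3,5-bis(allyloxy)phenoxy]-2-[2-(allyloxy)-4-(benzyloxy)phenyl]prop-2-enoic acid | C=CCOc1cc(OCC=C)cc(O/C=C(\C(=O)O)c2ccc(OCc3ccccc3)cc2OCC=C)c1
A3 | alternative 2 | 3-[2-hydroxy-3-(3-methylbut-2-enyl)-4-(triisopropylsilyloxy)phenyl]-5,7-bis(methoxymethoxy)-6,8-bis(3-methylbut-2-enyl)-4H-chromen-4-one | CC(C)=CCc1c(O[Si](C(C)C)(C(C)C)C(C)C)ccc(-c2coc3c(CC=C(C)C)c(OCOC)c(CC=C(C)C)c(OCOC)c3c2=O)c1O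
A4 | alternative 2 | (E)-4-[5,7-bis(methoxymethoxy)-6,8-bis(3-methylbut-2-enyl)-4-oxo-4H-chromen-3-yl]-1-diazobut-3-en-2-one | [N-]=[N+]=CC(=O)/C=C/c1coc2c(CC=C(C)C)c(OCOC)c(CC=C(C)C)c(OCOC)c2c1=O
A5 | alternative 2 | triisopropyl[(5-methylhex-4-en-1-yn-1-yl)oxy]silane | CC(C)=CCC#CO[Si](C(C)C)(C(C)C)C(C)C
A6 | alternative 3 | 6,8-diallyl-3-[3-allyl-4-(benzyloxy)-2-hydroxyphenyl]-5,7-dihydroxy-4H-chromen-4-one | C=CCc1c(O)c(CC=C)c2occ(-c3ccc(OCc4ccccc4)c(CC=C)c3O)c(=O)c2c1O
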